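The synthesis rests on cutting lactone ring B at O2–C3 and, in the same operation, at C4–C4a. It exploits that C3 is a dienylic carbinol carbon lying between benzylic C4 and the C1'=C2'–C3'=C4' diene: O2–C3 is therefore the C–O bond of an allylic carboxylate, and C4–C3–C1'–C4' is a conjugated triene in disguise. One enantioselective palladium-catalysed arylation/allylic carboxylation cascade joins a 6-halosalicylic acid to an achiral all-E C19 triene, closes ring B at O2–C3, sets C3 and unveils the (1'E,3'E)-diene, with no protecting group. The ring-closing precursor is a π-allylpalladium carboxylate formed in the flask.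

Key step: step 3

Numbering used below: isochroman-1-one numbering (C1 carbonyl, O2, C3, C4, C4a–C8a = benzene ring A, lactone = ring B), side chain C1'–C17'.

Assumption: the 6-bromosalicylic acid of step 3 is taken as a commercial compound, and the enantiomer of the chiral ligand that leads to the (R)-lactone is chosen in a pilot run, the mirror-image ligand giving the antipode.

Step 1
Reactants: 1 pentadec-1-ene; 2 (E)-but-2-enal (crotonaldehyde)
Product: 3 (E)-hexadec-2-enal
Conditions: second-generation Hoveyda–Grubbs catalyst (H2IMes)Cl2Ru(=CH-C6H4-2-OiPr) (2 mol%), 2 (5 equiv), CH2Cl2, 40 °C
Reagents that add atoms: none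
Why: Olefin cross-metathesis of a terminal alkene with an excess of the electron-poor partner crotonaldehyde should favour the cross product and give the (E)-enal under thermodynamic control, with propene leaving as a gas.

Step 2
Reactants: 3 (E)-hexadec-2-enal; 4 allyldiphenylphosphine oxide
Product: 7 (3E,5E)-nonadeca-1,3,5-triene, via lithiated allyldiphenylphosphine oxide 5 (not isolated), via lithium alkoxide adduct 6 (not isolated)
Conditions: 4, n-BuLi, THF, −78 °C; HMPA; then 3, −78 °C to rt
Reagents that add atoms: none
Why: Horner–Wittig olefination, in which the lithiated allylphosphine oxide should add through its α-carbon to the aldehyde carbonyl (1,2-addition, favoured by HMPA) and the adduct should lose lithium diphenylphosphinate by syn-elimination on warming to form the new C3=C4 alkene with E geometry, the existing E alkene being untouched.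

Step 3
Reactants: 7 (3E,5E)-nonadeca-1,3,5-triene; 8 2-bromo-6-hydroxybenzoic acid
Product: 10 (3R)-3-[(1E,3E)-heptadeca-1,3-dien-1-yl]-8-hydroxyisochroman-1-one, via pi-allylpalladium carboxylate 9 (not isolated)
Conditions: Pd2(dba)3·CHCl3 (2.5 mol%), chiral sulfinamide monophosphine ligand of the TY-Phos type (6 mol%), K2CO3 (1.5 equiv), 7 (1.3 equiv), 1,4-dioxane, 70 °C
Reagents that add atoms: none
Why: Proposed new method: zerovalent palladium inserts into the C–Br bond of 8, the aryl group adds syn to the unsubstituted terminal carbon of triene 7 (making the C4–C4a bond), and in the resulting π-allylpalladium carboxylate 9, whose allyl unit spans C3, C1' and C2' and stays conjugated to the 3'E alkene, the ortho carboxylate oxygen attacks C3 to form the O2–C3 bond and give back zerovalent palladium. The closest known reaction types are the palladium-catalysed heteroannulation of 1,3-dienes by ortho-halobenzoic acids (Larock type, racemic) and the enantioselective Heck/Tsuji–Trost annulation of 1,3-dienes with ortho-halophenols and ortho-haloanilines; new are the enantioselective capture by a carboxylate and the use of a conjugated triene in place of a diene. Ring B closes by a 6-exo allylic substitution in which O2 attacks the allyl terminus C3 while C1'=C2' forms outside the ring. The C3 stereocentre is controlled by the chiral ligand on palladium, which chooses the face of the terminal alkene in the migratory insertion; the carboxylate then attacks the syn,syn-allyl stereospecifically, so the same event fixes the 1'E geometry and leaves the 3'E alkene as it was. The step needs arylation at the terminal CH2 only (the one unhindered alkene carbon, and the only site that gives a fully delocalised pentadienyl-type palladium species) and C–O formation at C3 instead of C2' or C4' (only C3 lies within reach of the carboxylate for a strain-free six-membered ring, and only this mode keeps the diene conjugated). β-Hydride loss to a tetraene should be held back because palladium is bound as a π-allyl next to an intramolecular carboxylate, and the free C8 phenol cannot reach the allyl.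

Compound list
1 | pentadec-1-ene | CCCCCCCCCCCCCC=C | starting material
2 | (E)-but-2-enal (crotonaldehyde) | C/C=C/C=O | starting material
3 | (E)-hexadec-2-enal | CCCCCCCCCCCCC/C=C/C=O | intermediate
4 | allyldiphenylphosphine oxide | C=CCP(=O)(c1ccccc1)c1ccccc1 | starting material
5 | lithiated allyldiphenylphosphine oxide | C=C[CH-]P(=O)(c1ccccc1)c1ccccc1.[Li+] | intermediate (not isolated)
6 | lithium alkoxide adduct, lithium (5E)-3-(diphenylphosphoryl)nonadeca-1,5-dien-4-olate (diastereomer mixture) | CCCCCCCCCCCCC/C=C/C([O-])C(C=C)P(=O)(c1ccccc1)c1ccccc1.[Li+] | intermediate (not isolated)
7 | (3E,5E)-nonadeca-1,3,5-triene | CCCCCCCCCCCCC/C=C/C=C/C=C | intermediate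
8 | 2-bromo-6-hydroxybenzoic acid | OC(=O)c1c(O)cccc1Br | starting material
9 | pi-allylpalladium carboxylate of divalent palladium (chiral phosphine ligand on palladium not drawn) | [O-]C(=O)c1c(O)cccc1C[CH]1[CH]2[CH](/C=C/CCCCCCCCCCCCC)[Pd+]12 | intermediate (not isolated)
10 | (3R)-3-[(1E,3E)-heptadeca-1,3-dien-1-yl]-8-hydroxyisochroman-1-one (CNP0165705.1) | CCCCCCCCCCCCC/C=C/C=C/[C@H]1Cc2cccc(O)c2C(=O)O1 | target

Total step count: 3
Longest linear sequence: 3 steps (1 → 3 → 7 → 10)

Steps most likely to fail

Step 3 (labelled step). What may go wrong: ring closure at a distal terminus of the extended π-allyl (eight- or ten-membered lactones), β-hydride loss before C–O formation, slow oxidative addition into the electron-rich bromide while the triene oligomerises, or erosion of enantiopurity through re-ionisation of the dienylic O2–C3 bond by zerovalent palladium. The fallback uses known chemistry only and sets out from enal 3. Wittig two-carbon homologation of 3 with (triphenylphosphoranylidene)acetaldehyde (toluene, 80 °C) should give (2E,4E)-octadeca-2,4-dienal F1. Commercial 2-hydroxy-6-methylbenzoic acid is converted with acetone, (CF3CO)2O and CF3CO2H into 2,2,5-trimethyl-4H-1,3-benzodioxin-4-one F2. Lateral lithiation of F2 (LiN(iPr)2, THF, −78 °C) and 1,2-addition to F1 gives an alkoxide that should close onto the dioxinone carbonyl on warming, with loss of acetone, to give racemic 3-[(1E,3E)-heptadeca-1,3-dien-1-yl]-8-hydroxyisochroman-1-one F3. Ring B is then closed by acyl transfer instead of allylic substitution. Preparative HPLC on a chiral stationary phase separates the enantiomers, and the fallback comes back to the route at 10.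

Step 2. What may go wrong: attack of the ambident allyl anion through its γ-carbon or in a conjugate sense, and incomplete E-selectivity in the elimination, which would give branched dienes or a 3Z-triene that can electrocyclise and would misdirect the key step. The fallback sets out from enal 3. Wittig reaction with the stabilised ylide (triphenylphosphoranylidene)acetaldehyde (toluene, 80 °C) forms the C3=C4 alkene E-selectively and should give (2E,4E)-octadeca-2,4-dienal F4. Methylenation of F4 with methylenetriphenylphosphorane (from methyltriphenylphosphonium bromide and KOtBu, THF, 0 °C) then adds the terminal alkene, which has no geometry to control, and the fallback comes back to the route at 7.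

Step 1. What may go wrong: homodimerisation of the terminal alkene and double-bond migration caused by ruthenium hydride species, which would give chain-shortened enals that are hard to separate. The fallback sets out from alkene 1. Ozonolysis (O3, CH2Cl2, −78 °C; then PPh3) should give tetradecanal F5. Wittig reaction of F5 with (triphenylphosphoranylidene)acetaldehyde (1.05 equiv, toluene, 80 °C) should give the (E)-enal, and the fallback comes back to the route at 3.

Further compounds
F1 | step 3 | (2E,4E)-octadeca-2,4-dienal | CCCCCCCCCCCCC/C=C/C=C/C=O
F2 | step 3 | 2,2,5-trimethyl-4H-1,3-benzodioxin-4-one | Cc1cccc2OC(C)(C)OC(=O)c12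
F3 | step 3 | racemic 3-[(1E,3E)-heptadeca-1,3-dien-1-yl]-8-hydroxyisochroman-1-one | CCCCCCCCCCCCC/C=C/C=C/C1Cc2cccc(O)c2C(=O)O1
F4 | step 2 | (2E,4E)-octadeca-2,4-dienal | CCCCCCCCCCCCC/C=C/C=C/C=O
F5 | step 1 | tetradecanal | CCCCCCCCCCCCCC=O
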